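**Retrosynthetic overview**

- The target is (13S)-8α-formyloxylabdan-15-oic acid. The last operations are C15 oxidation and O-formylation of the C8 tertiary alcohol. C8–O and C9–H (both α) come from syn hydroboration of a C8=C9 alkene.
- C9–C11 is cut next: iron-catalysed coupling of a C9 enol triflate with a C11–C15 Grignard reagent, whose C13 centre comes from (R)-methyl hydrogen 3-methylglutarate.
- Structural feature: ring B (C5–C10) with the C8 methyl C17, plus C4 and one of its methyls, is the intact carbon skeleton of (R)-carvone. Its only stereocentre becomes C5, so ring A lacks just C1–C3 and one hydrogen.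
- Key disconnection C3–C4: a C4 radical, made by hydrogen-atom transfer to the isopropenyl group, closes onto an acrylate arm (C1–C3 with a removable ester on C2). The arm is set on C10 by two enolate alkylations (C20 methyl first, arm second, anti to isopropenyl).
- Ring order: ring B is present from the start; ring A is the only ring closed (key step); the side chain and the C8/C9 centres follow.

Key step: step 3

Remark: labdane numbering (C1–C20) is used for all intermediates. (R)-Methyl hydrogen 3-methylglutarate is taken as the commercial single enantiomer in place of desymmetrising 3-methylglutaric anhydride. Compounds 5–7 are carried as C2 epimer mixtures because C2 becomes CH2 in step 5.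

**Step 1**
Reactants: 1 (R)-carvone
Product: 2 6-methylcarvone, (5R)-2,6-dimethyl-5-(prop-1-en-2-yl)cyclohex-2-en-1-one, mixture of C6 epimers
Conditions: LiN(i-Pr)2, THF, −78 °C; MeI, −78 → 0 °C
Reagents that add atoms: methyl iodide, CI
Why: Kinetic deprotonation gives the cross-conjugated α′-lithium dienolate at carvone C6 (future C10), and its SN2 C-methylation (enolate alkylation) installs C20; the new centre forms unselectively, which does not matter because it is planarised again in step 2.

**Step 2**
Reactants: 2 6-methylcarvone; 3 methyl 2-(bromomethyl)acrylate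
Product: 4 methyl 2-{[(1S,6S)-1,3-dimethyl-2-oxo-6-(prop-1-en-2-yl)cyclohex-3-en-1-yl]methyl}prop-2-enoate (acrylate arm trans to isopropenyl, CH3 cis)
Conditions: LiN(i-Pr)2, THF, −78 °C; then 3, −78 °C → rt
Reagents that add atoms: none
Why: Enolate alkylation by SN2′ addition–elimination on the allylic bromide, in which the planar tetrasubstituted enolate carbon is attacked on the face anti to the neighbouring C5 isopropenyl group, so the quaternary C10 is set with the arm trans to isopropenyl.

**Step 3**
Reactants: 4 the trans acrylate-armed 6-methylcarvone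
Product: 5 methyl (5S,10S)-9-oxo-11-nordrim-7-ene-2-carboxylate (trans-decalin, 5α-H, 10β-CH3, C2 epimers)
Conditions: Fe(acac)3 (0.5 equiv), PhSiH3 (2.5 equiv), EtOH/(CH2OH)2 (5:1), 60 °C, 0.02 M
Reagents that add atoms: none
Why: An iron hydride formed from Fe(acac)3 and PhSiH3 transfers a hydrogen atom to the terminal CH2 of the electron-rich 1,1-disubstituted isopropenyl group (Markovnikov), which creates the second C4 methyl and a nucleophilic tertiary C4 radical. This radical adds to the unsubstituted terminus C3 of the acrylate (Giese addition), and the resulting α-ester radical at C2 is reduced by divalent iron to the enolate and protonated by ethanol, returning trivalent iron. The closest known reaction type is the metal-hydride hydrogen-atom-transfer reductive coupling of donor alkenes with acrylates in its ring-forming version. Ring A closes in a 6-endo-trig mode, preferred over 5-exo because attack at the substituted C2 would be hindered and would give an unstabilised primary radical. The only new stereocentre, C2, forms as a mixture and is removed in step 5, while the trans ring fusion follows from the trans-diequatorial C5 and C10 arms fixed in step 2. The step needs hydrogen-atom transfer to the isopropenyl group rather than to the enone or the acrylate, which the higher electron density of that alkene should secure, and high dilution suppresses intermolecular addition.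

**Step 4**
Reactants: 5 methyl 9-oxo-11-nordrim-7-ene-2-carboxylate
Product: 6 (5S,10S)-9-oxo-11-nordrim-7-ene-2-carboxylic acid (C2 epimers)
Conditions: LiOH·H2O, THF/MeOH/H2O (3:1:1), 50 °C; then 1 M HCl
Reagents that add atoms: lithium hydroxide, [Li+].[OH-]
Why: Ester saponification (BAc2); the enone has no α′-hydrogen (C10 is quaternary) and C5 is not acidic, so only the irrelevant C2 centre can epimerise.

**Step 5**
Reactants: 6 9-oxo-11-nordrim-7-ene-2-carboxylic acid
Product: 8 (4aS,8aS)-2,5,5,8a-tetramethyl-4a,5,6,7,8,8a-hexahydronaphthalen-1(4H)-one [(5S,10S)-11-nordrim-7-en-9-one], via Barton ester 7 (not isolated)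
Conditions: N-hydroxypyridine-2-thione, DCC, CH2Cl2, rt, dark; filter, then t-BuSH, benzene, hv (tungsten lamp), rt
Reagents that add atoms: none
Why: Barton reductive decarboxylation, in which the thiohydroxamate ester fragments in a radical chain to CO2 and a secondary C2 radical that takes a hydrogen atom from t-BuSH; the radical is too remote from the enone to cyclise, and C2 becomes CH2.

**Step 6**
Reactants: 8 (5S,10S)-11-nordrim-7-en-9-one
Product: 10 (4aS,8aS)-2,5,5,8a-tetramethyl-3,4,4a,5,6,7,8,8a-octahydronaphthalen-1-yl trifluoromethanesulfonate [(5S,10S)-11-nordrim-8-en-9-yl triflate], via lithium enolate 9 (not isolated)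
Conditions: LiBH(s-Bu)3, THF, −78 °C; then PhNTf2, −78 °C → rt
Reagents that add atoms: N-phenylbis(trifluoromethanesulfonimide), O=S(=O)(N(c1ccccc1)S(=O)(=O)C(F)(F)F)C(F)(F)F
Why: Conjugate (1,4) hydride reduction of a β-unsubstituted cyclohexenone whose carbonyl is shielded by quaternary C10, followed by O-triflation of the regiodefined C8=C9 enolate (enol triflate formation); no stereocentre is formed.

**Step 7**
Reactants: 11 methyl hydrogen (R)-3-methylglutarate [(3R)-5-methoxy-3-methyl-5-oxopentanoic acid]
Product: 12 methyl (3R)-5-hydroxy-3-methylpentanoate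
Conditions: BH3·SMe2, THF, 0 °C → rt; MeOH quench; used crude
Reagents that add atoms: none
Why: Chemoselective borane reduction of a carboxylic acid in the presence of a methyl ester (through the acyloxyborane), which differentiates the two ends of the symmetric C5 chain without touching the C3 stereocentre.

**Step 8**
Reactants: 12 methyl (3R)-5-hydroxy-3-methylpentanoate
Product: 13 methyl (3R)-5-(benzyloxy)-3-methylpentanoate
Conditions: BnOC(=NH)CCl3, TfOH (5 mol %), CH2Cl2/cyclohexane, 0 °C → rt
Reagents that add atoms: benzyl 2,2,2-trichloroacetimidate, ClC(Cl)(Cl)C(=N)OCc1ccccc1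
Why: Acid-catalysed O-benzylation with a trichloroacetimidate avoids the alkoxide, which would lactonise this δ-hydroxy ester, and the benzyl ether can later be removed under neutral conditions next to a formate.

**Step 9**
Reactants: 13 methyl (3R)-5-(benzyloxy)-3-methylpentanoate
Product: 14 (3S)-5-(benzyloxy)-3-methylpentan-1-ol
Conditions: LiAlH4, THF, 0 °C
Reagents that add atoms: none
Why: Hydride reduction of the ester to the primary alcohol; the benzyl ether is inert and the descriptor changes only through CIP priority.

**Step 10**
Reactants: 14 (3S)-5-(benzyloxy)-3-methylpentan-1-ol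
Product: 15 benzyl (3R)-5-bromo-3-methylpentyl ether
Conditions: CBr4, PPh3, CH2Cl2, 0 °C
Reagents that add atoms: carbon tetrabromide, BrC(Br)(Br)Br
Why: Appel bromination, an SN2 displacement of the oxyphosphonium at a primary carbon remote from the stereocentre.

**Step 11**
Reactants: 10 (5S,10S)-11-nordrim-8-en-9-yl triflate; 15 benzyl (3R)-5-bromo-3-methylpentyl ether
Product: 17 (13S)-15-(benzyloxy)labd-8-ene (5S,10S; tetrasubstituted C8=C9), via Grignard reagent 16 (not isolated)
Conditions: 15, Mg, THF, 40 °C; then add to 10, Fe(acac)3 (10 mol %), THF/NMP, −30 → 0 °C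
Reagents that add atoms: none
Why: Iron-catalysed Kumada-type cross-coupling of an alkenyl triflate with a primary alkyl Grignard reagent through a low-valent iron species, which is fast at low temperature and is expected to outrun β-hydride elimination; it forms the C9–C11 bond with no new stereocentre.

**Step 12**
Reactants: 17 (13S)-15-(benzyloxy)labd-8-ene
Product: 19 (13S)-15-(benzyloxy)labdan-8α-ol (5S,8R,9R,10S,13S), via alkylborane 18 (not isolated)
Conditions: BH3·THF (excess), THF, 0 °C → rt; then 3 M NaOH, 30% H2O2, 0 → 50 °C
Reagents that add atoms: hydrogen peroxide, OO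
Why: Hydroboration–oxidation: syn addition of B–H is expected on the α face, anti to the axial C10 methyl, with boron at the less hindered C8 and hydrogen at the neopentyl C9, and oxidation with retention then sets 8α-OH (8R) and 9α-H (9R) together.

**Step 13**
Reactants: 19 (13S)-15-(benzyloxy)labdan-8α-ol
Product: 20 (13S)-15-(benzyloxy)labdan-8α-yl formate
Conditions: HCO2Ac (acetic formic anhydride), pyridine, DMAP (cat.), CH2Cl2, 0 °C → rt
Reagents that add atoms: acetic formic anhydride, CC(=O)OC=O
Why: Acyl transfer from the mixed anhydride under nucleophilic catalysis, in which the small, more electrophilic formyl carbonyl is delivered to the hindered tertiary alcohol, and the basic medium avoids ionisation and elimination at C8.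

**Step 14**
Reactants: 20 (13S)-15-(benzyloxy)labdan-8α-yl formate
Product: 21 (13S)-15-hydroxylabdan-8α-yl formate
Conditions: H2 (1 atm), Pd/C, EtOAc, rt
Reagents that add atoms: none
Why: Hydrogenolysis of the benzyl ether under neutral conditions, which leave the base-labile tertiary formate intact.

**Step 15**
Reactants: 21 (13S)-15-hydroxylabdan-8α-yl formate
Product: 23 (13S)-8α-(formyloxy)labdan-15-oic acid (5S,8R,9R,10S,13S), the target, via aldehyde 22 (not isolated)
Conditions: TEMPO (0.2 equiv), PhI(OAc)2 (2.5 equiv), MeCN/H2O (1:1), rt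
Reagents that add atoms: water, O
Why: Oxoammonium (TEMPO) oxidation of the primary alcohol to the aldehyde, whose hydrate is oxidised on to the acid in a mildly acidic medium that should not cleave the formate or epimerise C13.

**Compound list**

1 | (R)-carvone | CC1=CC[C@@H](C(C)=C)CC1=O | starting material
2 | 6-methylcarvone, (5R)-2,6-dimethyl-5-(prop-1-en-2-yl)cyclohex-2-en-1-one, C6 epimers | CC1=CC[C@@H](C(C)=C)C(C)C1=O | intermediate
3 | methyl 2-(bromomethyl)acrylate | C=C(CBr)C(=O)OC | starting material
4 | methyl 2-{[(1S,6S)-1,3-dimethyl-2-oxo-6-(prop-1-en-2-yl)cyclohex-3-en-1-yl]methyl}prop-2-enoate | CC1=CC[C@@H](C(C)=C)[C@](C)(CC(=C)C(=O)OC)C1=O | intermediate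
5 | methyl (5S,10S)-9-oxo-11-nordrim-7-ene-2-carboxylate, C2 epimers | CC1=CC[C@H]2C(C)(C)CC(C(=O)OC)C[C@]2(C)C1=O | intermediate
6 | (5S,10S)-9-oxo-11-nordrim-7-ene-2-carboxylic acid, C2 epimers | CC1=CC[C@H]2C(C)(C)CC(C(=O)O)C[C@]2(C)C1=O | intermediate
7 | 2-thioxopyridin-1(2H)-yl (5S,10S)-9-oxo-11-nordrim-7-ene-2-carboxylate (Barton ester), C2 epimers | CC1=CC[C@H]2C(C)(C)CC(C(=O)ON3C=CC=CC3=S)C[C@]2(C)C1=O | intermediate
8 | (4aS,8aS)-2,5,5,8a-tetramethyl-4a,5,6,7,8,8a-hexahydronaphthalen-1(4H)-one | CC1=CC[C@H]2C(C)(C)CCC[C@]2(C)C1=O | intermediate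
9 | lithium (5S,10S)-11-nordrim-8-en-9-olate | CC1=C([O-])[C@@]2(C)CCCC(C)(C)[C@@H]2CC1.[Li+] | intermediate
10 | (4aS,8aS)-2,5,5,8a-tetramethyl-3,4,4a,5,6,7,8,8a-octahydronaphthalen-1-yl trifluoromethanesulfonate | CC1=C(OS(=O)(=O)C(F)(F)F)[C@@]2(C)CCCC(C)(C)[C@@H]2CC1 | intermediate
11 | methyl hydrogen (R)-3-methylglutarate | C[C@H](CC(=O)O)CC(=O)OC | starting material
12 | methyl (3R)-5-hydroxy-3-methylpentanoate | C[C@H](CCO)CC(=O)OC | intermediate
13 | methyl (3R)-5-(benzyloxy)-3-methylpentanoate | C[C@H](CCOCc1ccccc1)CC(=O)OC | intermediate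
14 | (3S)-5-(benzyloxy)-3-methylpentan-1-ol | C[C@H](CCOCc1ccccc1)CCO | intermediate
15 | benzyl (3R)-5-bromo-3-methylpentyl ether | C[C@H](CCOCc1ccccc1)CCBr | intermediate
16 | [(3R)-5-(benzyloxy)-3-methylpentyl]magnesium bromide | C[C@H](CCOCc1ccccc1)CC[Mg]Br | intermediate
17 | (13S)-15-(benzyloxy)labd-8-ene | CC1=C(CC[C@H](C)CCOCc3ccccc3)[C@@]2(C)CCCC(C)(C)[C@@H]2CC1 | intermediate
18 | [(13S)-15-(benzyloxy)labdan-8α-yl]borane | C[C@@H](CC[C@@H]1[C@@]2(C)CCCC(C)(C)[C@@H]2CC[C@@]1(C)B)CCOCc1ccccc1 | intermediate
19 | (13S)-15-(benzyloxy)labdan-8α-ol | C[C@@H](CC[C@@H]1[C@@]2(C)CCCC(C)(C)[C@@H]2CC[C@@]1(C)O)CCOCc1ccccc1 | intermediate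
20 | (13S)-15-(benzyloxy)labdan-8α-yl formate | C[C@@H](CC[C@@H]1[C@@]2(C)CCCC(C)(C)[C@@H]2CC[C@@]1(C)OC=O)CCOCc1ccccc1 | intermediate
21 | (13S)-15-hydroxylabdan-8α-yl formate | C[C@@H](CC[C@@H]1[C@@]2(C)CCCC(C)(C)[C@@H]2CC[C@@]1(C)OC=O)CCO | intermediate
22 | (13S)-8α-(formyloxy)labdan-15-al | C[C@@H](CC[C@@H]1[C@@]2(C)CCCC(C)(C)[C@@H]2CC[C@@]1(C)OC=O)CC=O | intermediate
23 | (13S)-8α-(formyloxy)labdan-15-oic acid | C[C@@H](CC[C@@H]1[C@@]2(C)CCCC(C)(C)[C@@H]2CC[C@@]1(C)OC=O)CC(=O)O | target

**Totals**

Total step count: 15. Longest linear sequence: 11 steps (steps 1–6 and 11–15, from (R)-carvone); the side-chain branch is steps 7–10.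

**Steps most likely to fail**

- **Step 3 (key step).** Hydrogen-atom transfer may go to the acrylate or the enone instead of the isopropenyl group. That would lead to simple reduction, or to the isomeric ring closure through a C2 radical. The C4 radical may also be reduced before it cyclises.
  Fallback, from 4 back to 5: Markovnikov addition of HBr (33% in AcOH, CH2Cl2, 0 °C) to the isopropenyl group would give tertiary bromide F1. Slow addition of Bu3SnH with AIBN in refluxing benzene then generates the same C4 radical by bromine abstraction, so the reagent no longer chooses among three alkenes. 6-endo cyclisation and hydrogen transfer from the stannane should give 5.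

- **Step 11.** Coupling at the tetrasubstituted C9 triflate, flanked by quaternary C10, may be slow. Cleavage of the triflate back to the ketone, homocoupling of the Grignard reagent, or β-hydride elimination could then dominate.
  Fallback, from 8 back to 17: conjugate reduction with LiBH(s-Bu)3 and protonation (aqueous NH4Cl, then NaOMe/MeOH equilibration) would give saturated ketone F2, with the C8 methyl equatorial. 1,2-Addition of the organocerium reagent made from Grignard reagent 16 and anhydrous CeCl3 (THF, −78 °C) would give tertiary alcohol F3. Dehydration (SOCl2, pyridine, 0 °C, then TsOH in benzene to equilibrate the alkene into the tetrasubstituted position) should give 17.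

- **Step 12.** Addition of borane to the hindered tetrasubstituted alkene may be sluggish. Regiocontrol (boron at C9) or facial control could be lost, and boron could migrate if the reaction is forced thermally.
  Fallback, from 17 back to 19: epoxidation with mCPBA (CH2Cl2, NaHCO3, 0 °C) on the α face would give 8α,9α-epoxide F4. Reductive opening with Cp2TiCl (trivalent titanium, from Cp2TiCl2 and Mn dust) and 1,4-cyclohexadiene in THF is expected to cleave the more congested C9–O bond, leaving the titanium alkoxide on C8. Hydrogen-atom transfer to the C9 radical from the α face should then give 19.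

**Further compounds**

F1 | step 3 | methyl 2-{[(1S,6R)-6-(2-bromopropan-2-yl)-1,3-dimethyl-2-oxocyclohex-3-en-1-yl]methyl}prop-2-enoate | CC1=CC[C@@H](C(C)(C)Br)[C@](C)(CC(=C)C(=O)OC)C1=O
F2 | step 11 | (2R,4aS,8aS)-2,5,5,8a-tetramethyloctahydronaphthalen-1(2H)-one (8βH-11-nordriman-9-one) | C[C@@H]1CC[C@H]2C(C)(C)CCC[C@]2(C)C1=O
F3 | step 11 | (13S)-15-(benzyloxy)-8βH-labdan-9-ol, C9 epimers | C[C@@H]1CC[C@H]2C(C)(C)CCC[C@]2(C)C1(O)CC[C@H](C)CCOCc3ccccc3
F4 | step 12 | (13S)-15-(benzyloxy)-8α,9α-epoxylabdane | C[C@@H](CC[C@@]12O[C@]1(C)CC[C@H]3C(C)(C)CCC[C@]23C)CCOCc4ccccc4
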